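**Retrosynthetic overview**
1. All five benzene rings are bought as methoxy-arenes; no ring is built. Only the four diaryl ether C–O bonds are made, then all twelve methyl ethers are cleaved at once.
2. Last C–O bond: ring C oxygen to ring D carbon (Ullmann), which splits the permethyl ether into an ABC phenol and a DE aryl bromide.
3. DE bromide: ring D oxygen to ring E carbon by Chan–Lam coupling of a bromophenol with an arylboronic acid (the bromide survives).
4. ABC phenol: ring B oxygen to ring C carbon by SNAr on an ortho-fluorobenzaldehyde, whose CHO is the masked ring C phenol (Dakin oxidation); ring A oxygen to ring B carbon by Ullmann.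
5. Order of joining: D–E; B–C; A–BC; unmask ring C phenol; ABC + DE; global demethylation.

Assumption: the SMILES has no stereocentre and no hindered axis, so the target is achiral and no stereocontrol is needed; the four methoxy-arene building blocks are taken as catalogue chemicals.

**Step 1**
Reactants: 1 4-bromo-2,6-dimethoxyphenol; 2 (3,4,5-trimethoxyphenyl)boronic acid
Product: 3 5-bromo-1,3-dimethoxy-2-(3,4,5-trimethoxyphenoxy)benzene (DE bromide)
Conditions: Cu(OAc)2 (1.0 equiv), pyridine (5 equiv), 2 (2.5 equiv), 4 Å MS, CH2Cl2, dry air, rt, 48 h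
Reagents that add atoms: none
Why: Chan–Lam–Evans oxidative O-arylation by divalent copper (kept divalent by air) joins the hindered phenol to the electron-rich boronic acid at room temperature, where the aryl bromide is inert and the para-bromine blocks oxidative phenol dimerisation; no stereocentre is formed.

**Step 2**
Reactants: 1 4-bromo-2,6-dimethoxyphenol; 4 2-fluoro-4,6-dimethoxybenzaldehyde
Product: 5 2-(4-bromo-2,6-dimethoxyphenoxy)-4,6-dimethoxybenzaldehyde
Conditions: Cs2CO3 (1.5 equiv), DMSO, 110 °C, N2, 16 h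
Reagents that add atoms: none
Why: Nucleophilic aromatic substitution (SNAr) in which the ortho-formyl group stabilises the Meisenheimer adduct and fluoride leaves, while the unactivated aryl bromide is untouched; no stereocentre is formed.

**Step 3**
Reactants: 5 2-(4-bromo-2,6-dimethoxyphenoxy)-4,6-dimethoxybenzaldehyde; 6 2,4,6-trimethoxyphenol
Product: 7 2-[2,6-dimethoxy-4-(2,4,6-trimethoxyphenoxy)phenoxy]-4,6-dimethoxybenzaldehyde (ABC aldehyde)
Conditions: CuI (10 mol %), picolinic acid (20 mol %), K3PO4 (2 equiv), 6 (1.5 equiv), degassed DMSO, 90 °C, Ar, 24 h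
Reagents that add atoms: none
Why: Ligand-accelerated Ullmann diaryl ether synthesis with monovalent copper couples a di-ortho-substituted phenol to a sterically open aryl bromide (hydrogen on both sides), and the non-enolisable electron-rich aldehyde tolerates phosphate base; no stereocentre is formed.

**Step 4**
Reactants: 7 ABC aldehyde
Product: 9 2-[2,6-dimethoxy-4-(2,4,6-trimethoxyphenoxy)phenoxy]-4,6-dimethoxyphenol (ABC phenol), via aryl formate 8 (not isolated)
Conditions: mCPBA (1.2 equiv), CH2Cl2, 0 °C → rt; then K2CO3 (cat.), MeOH, rt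
Reagents that add atoms: mCPBA (3-chloroperoxybenzoic acid), OOC(=O)c1cccc(Cl)c1
Why: Dakin-type Baeyer–Villiger oxidation in which the electron-rich trioxygenated aryl group migrates in preference to hydrogen to give the aryl formate, which is methanolysed to the phenol; no stereocentre is formed.

**Step 5**
Reactants: 9 ABC phenol; 3 DE bromide
Product: 10 1,5-dimethoxy-3-[2,6-dimethoxy-4-(2,4,6-trimethoxyphenoxy)phenoxy]-2-[3,5-dimethoxy-4-(3,4,5-trimethoxyphenoxy)phenoxy]benzene (dodeca-O-methyl ether of the target)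
Conditions: CuI (20 mol %), picolinic acid (40 mol %), K3PO4 (2 equiv), 3 (1.3 equiv), degassed DMSO, 100 °C, Ar, 36 h
Reagents that add atoms: none
Why: A second Ullmann diaryl ether coupling with monovalent copper, again pairing a hindered phenol with an aryl bromide that has no ortho substituent, which is the favourable steric arrangement for this reaction; no stereocentre is formed.

**Step 6**
Reactants: 10 dodeca-O-methyl ether
Product: 12 2-[4-[2-[3,5-dihydroxy-4-(3,4,5-trihydroxyphenoxy)phenoxy]-3,5-dihydroxyphenoxy]-3,5-dihydroxyphenoxy]benzene-1,3,5-triol (CNP0227069.0), via per-O-dibromoboryl ether 11 (not isolated)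
Conditions: BBr3 (30 equiv, 1 M in CH2Cl2), CH2Cl2, −78 °C → rt, 24 h; then H2O, 0 °C; Sephadex LH-20 (MeOH) under Ar
Reagents that add atoms: none
Why: Lewis-acid ether cleavage in which BBr3 complexes each methoxy oxygen and bromide removes the methyl group by SN2, while the diaryl ether bonds are inert because both carbons are sp2; aqueous quench hydrolyses the O–B bonds and no stereocentre is involved.

**Compound list**
1 | 4-bromo-2,6-dimethoxyphenol | COc1cc(Br)cc(OC)c1O | starting material
2 | (3,4,5-trimethoxyphenyl)boronic acid | COc1cc(B(O)O)cc(OC)c1OC | starting material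
3 | 5-bromo-1,3-dimethoxy-2-(3,4,5-trimethoxyphenoxy)benzene | COc1cc(Br)cc(OC)c1Oc1cc(OC)c(OC)c(OC)c1 | intermediate
4 | 2-fluoro-4,6-dimethoxybenzaldehyde | COc1cc(F)c(C=O)c(OC)c1 | starting material
5 | 2-(4-bromo-2,6-dimethoxyphenoxy)-4,6-dimethoxybenzaldehyde | COc1cc(Oc2c(OC)cc(Br)cc2OC)c(C=O)c(OC)c1 | intermediate
6 | 2,4,6-trimethoxyphenol | COc1cc(OC)c(O)c(OC)c1 | starting material
7 | 2-[2,6-dimethoxy-4-(2,4,6-trimethoxyphenoxy)phenoxy]-4,6-dimethoxybenzaldehyde | COc1cc(Oc2c(OC)cc(Oc3c(OC)cc(OC)cc3OC)cc2OC)c(C=O)c(OC)c1 | intermediate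
8 | 2-[2,6-dimethoxy-4-(2,4,6-trimethoxyphenoxy)phenoxy]-4,6-dimethoxyphenyl formate | COc1cc(Oc2c(OC)cc(Oc3c(OC)cc(OC)cc3OC)cc2OC)c(OC=O)c(OC)c1 | intermediate
9 | 2-[2,6-dimethoxy-4-(2,4,6-trimethoxyphenoxy)phenoxy]-4,6-dimethoxyphenol | COc1cc(Oc2c(OC)cc(Oc3c(OC)cc(OC)cc3OC)cc2OC)c(O)c(OC)c1 | intermediate
10 | 1,5-dimethoxy-3-[2,6-dimethoxy-4-(2,4,6-trimethoxyphenoxy)phenoxy]-2-[3,5-dimethoxy-4-(3,4,5-trimethoxyphenoxy)phenoxy]benzene | COc1cc(OC)c(Oc2cc(OC)c(Oc3cc(OC)cc(OC)c3Oc3cc(OC)c(Oc4cc(OC)c(OC)c(OC)c4)c(OC)c3)c(OC)c2)c(OC)c1 | intermediate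
11 | dodeca-O-(dibromoboryl) ether of the target (idealised form of the boron-bound polyphenol) | BrB(Br)Oc1cc(OB(Br)Br)c(Oc2cc(OB(Br)Br)c(Oc3cc(OB(Br)Br)cc(OB(Br)Br)c3Oc3cc(OB(Br)Br)c(Oc4cc(OB(Br)Br)c(OB(Br)Br)c(OB(Br)Br)c4)c(OB(Br)Br)c3)c(OB(Br)Br)c2)c(OB(Br)Br)c1 | intermediate
12 | 2-[4-[2-[3,5-dihydroxy-4-(3,4,5-trihydroxyphenoxy)phenoxy]-3,5-dihydroxyphenoxy]-3,5-dihydroxyphenoxy]benzene-1,3,5-triol | Oc1cc(O)c(Oc2cc(O)c(Oc3cc(O)cc(O)c3Oc3cc(O)c(Oc4cc(O)c(O)c(O)c4)c(O)c3)c(O)c2)c(O)c1 | target

**Totals**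
Total step count: 6.
Longest linear sequence: 5 steps (steps 2, 3, 4, 5, 6); step 1 is the convergent branch.

**Three steps most likely to fail, with fallbacks**

Step 5 (coupling of two large fragments at a phenol flanked by methoxy and aryloxy groups). The fallback reverses the polarity of the bromide partner and sets out from 3. Miyaura borylation of 3 (bis(pinacolato)diboron, Pd(dppf)Cl2, KOAc, dioxane, 90 °C) gives 2-[3,5-dimethoxy-4-(3,4,5-trimethoxyphenoxy)phenyl]-4,4,5,5-tetramethyl-1,3,2-dioxaborolane F4. F4 (2 equiv) is then joined to phenol 9 by room-temperature Chan–Lam coupling (Cu(OAc)2, pyridine, boric acid additive, 4 Å MS, MeCN, dry air), the same kind of reaction that makes the equally hindered ether in step 1. The fallback comes back to the route at 10.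

Step 2 (SNAr of a di-ortho-substituted phenoxide on a fluorobenzaldehyde deactivated by two methoxy donors). The fallback makes the A–B ether first and closes the B–C ether by copper catalysis instead of SNAr; it sets out from 1 and 6. Phenol 1 is benzylated (benzyl bromide, BrCc1ccccc1, K2CO3, DMF) to 2-(benzyloxy)-5-bromo-1,3-dimethoxybenzene F1. Ullmann coupling of F1 with 6 (CuI, picolinic acid, K3PO4, DMSO, 90 °C) gives 2-(benzyloxy)-1,3-dimethoxy-5-(2,4,6-trimethoxyphenoxy)benzene F2. Hydrogenolysis (H2, 10% Pd on carbon, EtOAc/MeOH) frees 2,6-dimethoxy-4-(2,4,6-trimethoxyphenoxy)phenol F3. F3 is coupled with commercial 2-bromo-4,6-dimethoxybenzaldehyde (COc1cc(Br)c(C=O)c(OC)c1) under the same CuI/picolinic acid conditions, where the ortho-formyl group assists the copper insertion. The fallback comes back at 7 and so also bypasses step 3.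

Step 6 (twelve-fold demethylation, with risk of incomplete cleavage and of air oxidation of the free dodecaphenol on isolation). The fallback does not isolate the free phenol directly; it sets out from 10. After BBr3 treatment the mixture is quenched with MeOH and evaporated, and the crude polyphenol is peracetylated (Ac2O, pyridine, DMAP, rt) to the dodecaacetate of the target F5. F5 is stable on silica, so under-demethylated acetates can be separated and returned to BBr3. Pure F5 is deacetylated under argon (NaOMe cat., MeOH, 0 °C, then acidic ion-exchange resin), coming back at 12.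

**Further compounds**
F1 | step 2 | 2-(benzyloxy)-5-bromo-1,3-dimethoxybenzene | COc1cc(Br)cc(OC)c1OCc1ccccc1
F2 | step 2 | 2-(benzyloxy)-1,3-dimethoxy-5-(2,4,6-trimethoxyphenoxy)benzene | COc1cc(OC)c(Oc2cc(OC)c(OCc3ccccc3)c(OC)c2)c(OC)c1
F3 | step 2 | 2,6-dimethoxy-4-(2,4,6-trimethoxyphenoxy)phenol | COc1cc(OC)c(Oc2cc(OC)c(O)c(OC)c2)c(OC)c1
F4 | step 5 | 2-[3,5-dimethoxy-4-(3,4,5-trimethoxyphenoxy)phenyl]-4,4,5,5-tetramethyl-1,3,2-dioxaborolane | COc1cc(B2OC(C)(C)C(C)(C)O2)cc(OC)c1Oc1cc(OC)c(OC)c(OC)c1
F5 | step 6 | dodeca-O-acetate of the target | CC(=O)Oc1cc(OC(C)=O)c(Oc2cc(OC(C)=O)c(Oc3cc(OC(C)=O)cc(OC(C)=O)c3Oc3cc(OC(C)=O)c(Oc4cc(OC(C)=O)c(OC(C)=O)c(OC(C)=O)c4)c(OC(C)=O)c3)c(OC(C)=O)c2)c(OC(C)=O)c1
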